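## Structural features

The target is pentacyclic. An α-methyl-γ-butyrolactone is cis-fused to a cyclopentane; the cyclopentane shares its CH–C(quaternary) edge with a six-membered lactam; the lactam nitrogen is tied back to the same quaternary carbon through a CH2–CH2–CH2–CH(OH) chain. Nitrogen and the quaternary carbon are therefore the bridgeheads of a 1-azabicyclo[4.3.1]decan-10-one, and a second, cis-2,4-disubstituted α-methyl-γ-butyrolactone hangs from the N–CH carbon through its O–CH carbon. Ten stereocentres are present: six form the unbroken chain CH(OH)–C(quaternary)–CH(Et)–CH(O)–CH–CH(CH3), a seventh (the ring-fusion CH next to the quaternary carbon) closes the cyclopentane, and the N–CH/O–CH pair of the side chain is threo. The bridgehead amide cannot be planar and is open to nucleophiles and to aqueous acid or base. The methyl group of the fused lactone lies on the concave face and can epimerise, and a free amine next to the side lactone can take over its acyl group. The real difficulty is the quaternary carbon, common to three rings and flanked by three stereocentres, together with the bridged lactam. The feature used by the key step is the cyclopentane bond between the lactone β-carbon and the CH that carries the lactam CH2: both carbons are β to a carbonyl once the N–CH carbon is drawn as an ester, and they are 1,5-related through the lactone O–CH, the CH(Et) and the quaternary carbon.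

## Logic of the disconnections

32 ⇒ 31. The O–Si bond of the carbinol is cut. The silyl ether is kept through the ring expansion because a bulky equatorial silyloxy group fixes the cyclohexane chair and prevents chelation or retro-aldol. The forward step must remove silicon without opening the twisted amide.

31 ⇒ 30. The N–CH2 bond of the seven-membered ring is cut and that CH2 is reconnected to the carbonyl carbon (retro-Schmidt). This removes the bridged amide and one ring and leaves a cyclohexanone with an azide three carbons from its quaternary α-carbon. The forward step demands that the ring CH2, not the quaternary carbon, migrates.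

30 ⇒ 29 ⇒ 27. The ketone is masked again as its dioxolane (two C–O bonds) and the azide is traced to a sulfinamide (N–S bond). The free amine must never meet the ketone (cyclic imine) and may meet the neighbouring lactone only briefly (O→N acyl shift).

27 ⇒ 26 ⇒ 23 + 25. After removal of the two lactone ring hydrogens (alkene of a butenolide), the bond between the N–CH carbon and the lactone O–CH carbon is cut (vinylogous Mannich). The whole side lactone then comes from one five-carbon furanone, 25 ⇐ 24. The forward steps must control the imine face, the threo relation and the cis methyl group.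

23 ⇒ 21 ⇒ 20 ⇒ 19 ⇒ 18. The C=N bond is cut and the two-carbon arm is taken back through aldehyde, alcohol and acid to a benzyl ester (benzyl C–O bond). This ester must be distinguishable from the γ-lactone, which is why it is benzyl.

18 ⇒ 17. The cyclopentane bond between the lactone β-carbon and the carbon bearing the CH2CO2Bn arm is cut. One ring and three stereocentres disappear; what remains is a butenolide and an enoate on one quaternary carbon. The forward step must place the ester arm trans to the lactone and protonate the lactone enolate on the convex face.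

17 ⇒ 16 ⇒ 14 ⇒ 12 + 13 (+ 15). The butenolide C=C bond (ring-closing metathesis), the ester C–O bond and then the carbinol–vinyl C–C bond are cut, leaving an aldehyde. The addition must follow the Felkin–Anh sense to set the lactone O–CH carbon, and the enoate must stay out of the metathesis.

12 ⇒ 11 ⇒ 9. The aldehyde is traced to a terminal alkene (C=C bond, one carbon lost on ozonolysis) and the enoate C=C bond to a saturated ester. The base-mediated dehydrogenation has to come before any butenolide exists, and ozone must select the terminal alkene.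

9 ⇒ 8 ⇒ 7. After the ketal, the bond between the quaternary carbon and the CH(Et) carbon is cut and an O–CH2 bond re-formed (retro-Claisen). Both the quaternary and the ethyl-bearing stereocentres are thereby traced to one carbinol stereocentre and a Z-alkene. The forward step needs a chair transition state and attack anti to the silyloxy group.

7 ⇒ 5 ⇒ 3 + 4 ⇒ 1 + 2. The O–Si bond, the carbinol C–H bond (enantioselective reduction), the enol ether C–O bond and the Michael C–C bond are cut in turn. The demand is catalyst control at a vinylogous ester carbonyl.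

## Other disconnections considered

Alternative 1: The cut removes three cyclopentane bonds at once: the two bonds to the future lactone O–CH carbon (drawn as a ketone) and the bond between the future quaternary carbon and the ring-fusion CH. In the forward direction, amide-tethered enyne A1 would be cyclocarbonylated with Co2(CO)8 and an amine N-oxide promoter to bicyclic lactam enone A2.
- In its favour: three C–C bonds, the cyclopentenone and the six-membered lactam form in one operation from a short acyclic amide, and the ring-fusion CH is set relative to the N–CH carbon. On bonds and rings per step, and on the number of steps needed to reach the key intermediate, this is better than the chosen plan.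
- Against it here: the alkyne is a conjugated alkynoyl amide, a reluctant partner, and a 1,7-enyne closes more slowly than a 1,6-enyne. The future quaternary carbon is still sp2 in A2 and would have to be made by conjugate addition of a four-carbon chain to a tetrasubstituted, amide-conjugated enone. The seven-membered ring would then have to be closed by N-alkylation of a planar lactam that must twist as the bond forms. The fused lactone, its methyl group and the ethyl-bearing carbon all remain to be set on the cyclopentanone.
- Comparison: equal to the chosen plan in leaving the lactone methyl group to a protonation or hydrogenation. Weaker on structure and mechanism, because the two hardest features (quaternary stereocentre, twisted amide) come late by reactions without built-in control. The chosen plan sets the quaternary carbon early by a sigmatropic shift and forms the amide from a tetrahedral intermediate.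

Alternative 2: The cut removes the N–CH2 bond and the bond between the quaternary carbon and the carbinol carbon together. In the forward direction, α-bromo N–H lactam A3 would lose HBr with a mild carbonate base in a fluorinated alcohol; the cyclic aza-oxyallyl cation would add across the two α-carbons of furan A4 to give oxygen-bridged cycloadduct A5. Hydrogenation and reductive opening of the N,O-acetal C–O bond would then leave the carbinol.
- In its favour: the bridged amide, the quaternary carbon and the C–O stereocentre arise in one step, two bonds at once, close to the end and without an azide. On the construction of the bridged lactam this is better than the chosen plan, whose ring expansion has an uncertain regiochemistry, and the endgame is shorter.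
- Against it here: aza-oxyallyl cations are established mainly for N-alkoxy amides; an N-alkyl lactam whose cationic carbon carries three ring bonds is a much less stabilised case. The face of attack relative to the cyclopentane and the endo/exo sense (which fixes the carbinol configuration) are not secured by anything in A3. The reductive opening must ionise only the C–O bond at the N–CH carbon, through a bridgehead N-acyliminium ion.
- Comparison: A3 still contains the cyclopentane with five of its stereocentres, both lactones and the six-membered lactam, so the cyclopentane problem is equal in both plans and could even be solved by the same reductive coupling. The alternative is better in step economy after that point and weaker in precedent for its reactive intermediate.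

Alternative 3: The cut is the lactone C–O bond at the ring-fusion carbon, leading back to a cyclobutanone. In the forward direction methylketene A6 and cyclopentadiene A7 would give racemic endo ketone A8; a cyclohexanone monooxygenase (O2, reduced nicotinamide cofactor) would insert oxygen next to the bridgehead of one enantiomer to give lactone A9.
- In its favour: two steps from bulk chemicals reach the cis-fused lactone with three of the target's stereocentres under enzyme control, and the concave methyl group comes directly from the endo cycloadduct. For this triad the alternative is better than the chosen plan, which relies on a kinetic protonation, and it needs no auxiliary.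
- Against it here: the enzyme sends the other enantiomer to the regioisomeric lactone, so at most half of A8 is useful. A9 lacks the ethyl group, the quaternary carbon and the acetic acid arm; these would have to be added one by one to the allylic CH2 and the two alkene carbons of a base-sensitive lactone, including a quaternary centre beside a ring fusion.
- Comparison: mechanistically the oxygen insertion with retention is as reliable as anything in the chosen plan. In step economy the alternative is better for the first three stereocentres and worse overall, because the chosen plan closes the cyclopentane last, around a quaternary carbon that is already complete.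

Key step: step 11

Remark on the chemistry: the key-step precursor 17 and product 18 were re-derived from the target; their constitution and every stereodescriptor agree with it, so no structural correction was needed. They are used as benzyl instead of methyl esters (a spectator change), because a benzyl ester can be removed by hydrogenolysis and taken to the aldehyde without touching the γ-lactone, which a hydride reduction of a methyl ester could not guarantee.

Assumption: benzyl acrylate, (Z)-pent-2-en-1-ol, vinylmagnesium bromide, methacryloyl chloride, (S)-tert-butanesulfinamide and 3-methylfuran-2(5H)-one are bought. TBS = tert-butyl(dimethyl)silyl; TIPS = triisopropylsilyl.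

## Route

Step 1
Reactants: 1 cyclohexane-1,3-dione; 2 benzyl acrylate
Product: 3 benzyl 3-(2,6-dioxocyclohexyl)propanoate
Conditions: Et3N (0.2 equiv), MeCN, 50 °C, 1 in excess
Reagents that add atoms: none
Why: Base-catalysed Michael addition of the acidic dione C2–H to the acrylate; the excess of dione limits double addition, and no stereocentre is formed.

Step 2
Reactants: 3 benzyl 3-(2,6-dioxocyclohexyl)propanoate; 4 (Z)-pent-2-en-1-ol
Product: 5 benzyl 3-{6-oxo-2-[(2Z)-pent-2-en-1-yloxy]cyclohex-1-en-1-yl}propanoate
Conditions: TsOH·H2O (5 mol %), PhH, reflux, Dean–Stark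
Reagents that add atoms: none
Why: Acid-catalysed vinylogous esterification of the 2-substituted dione with azeotropic removal of water; the primary Z-allylic alcohol is not ionised under these conditions, so the alkene geometry should be kept.

Step 3
Reactants: 5 benzyl 3-{6-oxo-2-[(2Z)-pent-2-en-1-yloxy]cyclohex-1-en-1-yl}propanoate
Product: 7 benzyl 3-{(6R)-6-TBSO-2-[(2Z)-pent-2-en-1-yloxy]cyclohex-1-en-1-yl}propanoate, via allylic alcohol 6 (not isolated)
Conditions: (S)-2-methyl-CBS-oxazaborolidine (20 mol %), BH3·SMe2 (0.7 equiv, slow addition), THF, −30 °C; NaHCO3 work-up; then TBSCl, imidazole, DMF, rt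
Reagents that add atoms: tert-butyl(chloro)dimethylsilane, CC(C)(C)[Si](C)(C)Cl
Why: Corey–Bakshi–Shibata reduction: the oxazaborolidine binds the carbonyl with the substituted alkene side as the large group and the CH2 side as the small one, which should give the (R)-carbinol. The acid-labile alkoxy allylic alcohol 6 is silylated crude under basic conditions.

Step 4
Reactants: 7 benzyl 3-{(6R)-6-TBSO-2-[(2Z)-pent-2-en-1-yloxy]cyclohex-1-en-1-yl}propanoate
Product: 8 benzyl 3-{(1S,2R)-2-TBSO-6-oxo-1-[(3R)-pent-1-en-3-yl]cyclohexyl}propanoate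
Conditions: PhMe (0.05 M), Et3N (trace), sealed tube, 170 °C
Reagents that add atoms: none
Why: Thermal Claisen rearrangement through a chair transition state. Bonding on the ring face anti to the pseudo-axial silyloxy group sets the quaternary carbon with the new arm trans to OTBS; the Z-alkene holds ethyl pseudo-axial, which translates into the required configuration at the ethyl-bearing carbon.

Step 5
Reactants: 8 benzyl 3-{(1S,2R)-2-TBSO-6-oxo-1-[(3R)-pent-1-en-3-yl]cyclohexyl}propanoate
Product: 9 benzyl 3-{(6S,7R)-7-TBSO-6-[(3R)-pent-1-en-3-yl]-1,4-dioxaspiro[4.5]decan-6-yl}propanoate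
Conditions: TMSOCH2CH2OTMS, TMSOTf (10 mol %), CH2Cl2, −78 → −20 °C
Reagents that add atoms: 1,2-bis(trimethylsilyloxy)ethane, C[Si](C)(C)OCCO[Si](C)(C)C
Why: Ketalisation of the hindered ketone with the bis-silyl ether of ethylene glycol, driven by formation of hexamethyldisiloxane; it masks the ketone against enolisation (step 6), the Grignard reagent (step 8) and divalent samarium (step 11).

Step 6
Reactants: 9 benzyl 3-{(6S,7R)-7-TBSO-6-[(3R)-pent-1-en-3-yl]-1,4-dioxaspiro[4.5]decan-6-yl}propanoate
Product: 11 benzyl (2E)-3-{(6S,7R)-7-TBSO-6-[(3R)-pent-1-en-3-yl]-1,4-dioxaspiro[4.5]decan-6-yl}prop-2-enoate, via α-selanyl ester 10 (not isolated)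
Conditions: LiN(iPr)2, THF, −78 °C; PhSeBr; then H2O2 (30%), pyridine, CH2Cl2, 0 °C → rt
Reagents that add atoms: none
Why: Selenenylation of the ester enolate and selenoxide syn-elimination; the only β-hydrogens are on the CH2 next to the quaternary carbon, so the (E)-enoate should form. The step is placed here because no base-sensitive butenolide exists yet.

Step 7
Reactants: 11 benzyl (2E)-3-{(6S,7R)-7-TBSO-6-[(3R)-pent-1-en-3-yl]-1,4-dioxaspiro[4.5]decan-6-yl}prop-2-enoate
Product: 12 benzyl (2E)-3-{(6S,7R)-7-TBSO-6-[(2S)-1-oxobutan-2-yl]-1,4-dioxaspiro[4.5]decan-6-yl}prop-2-enoate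
Conditions: O3, CH2Cl2/MeOH, pyridine, −78 °C (Sudan Red 7B end point); Me2S, −78 °C → rt
Reagents that add atoms: ozone, [O-][O+]=O
Why: Ozonolysis with reductive work-up; the electron-rich terminal alkene should react far faster than the hindered, electron-poor enoate. The aldehyde is used at once to avoid epimerisation at its α-carbon (the S descriptor is a priority change only).

Step 8
Reactants: 12 benzyl (2E)-3-{(6S,7R)-7-TBSO-6-[(2S)-1-oxobutan-2-yl]-1,4-dioxaspiro[4.5]decan-6-yl}prop-2-enoate; 13 vinylmagnesium bromide
Product: 14 benzyl (2E)-3-{(6S,7R)-7-TBSO-6-[(3S,4S)-4-hydroxyhex-5-en-3-yl]-1,4-dioxaspiro[4.5]decan-6-yl}prop-2-enoate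
Conditions: CH2=CHMgBr (1.3 equiv), THF, −78 °C
Reagents that add atoms: none
Why: Grignard addition under Felkin–Anh control: the quaternary carbon is the large group anti to the incoming vinyl and the nucleophile passes the hydrogen rather than the ethyl group, which should give the (4S)-carbinol (ethyl and oxygen syn). At −78 °C the aldehyde reacts before either ester.

Step 9
Reactants: 14 benzyl (2E)-3-{(6S,7R)-7-TBSO-6-[(3S,4S)-4-hydroxyhex-5-en-3-yl]-1,4-dioxaspiro[4.5]decan-6-yl}prop-2-enoate; 15 methacryloyl chloride
Product: 16 benzyl (2E)-3-{(6S,7R)-7-TBSO-6-[(3S,4S)-4-(2-methylprop-2-enoyloxy)hex-5-en-3-yl]-1,4-dioxaspiro[4.5]decan-6-yl}prop-2-enoate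
Conditions: Et3N, DMAP (cat.), CH2Cl2, 0 °C → rt
Reagents that add atoms: none
Why: DMAP-catalysed acylation of the secondary allylic alcohol; no stereocentre is touched.

Step 10
Reactants: 16 benzyl (2E)-3-{(6S,7R)-7-TBSO-6-[(3S,4S)-4-(2-methylprop-2-enoyloxy)hex-5-en-3-yl]-1,4-dioxaspiro[4.5]decan-6-yl}prop-2-enoate
Product: 17 benzyl (2E)-3-{(6S,7R)-7-TBSO-6-{(1S)-1-[(2S)-4-methyl-5-oxo-2,5-dihydrofuran-2-yl]propyl}-1,4-dioxaspiro[4.5]decan-6-yl}prop-2-enoate
Conditions: second-generation Grubbs catalyst (10 mol %), PhMe (5 mM), 80 °C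
Reagents that add atoms: none
Why: Ring-closing metathesis of the allyl methacrylate to the α-methylbutenolide: the catalyst loads on the vinyl group and closes the five-membered lactone with loss of ethylene. The E-enoate on the quaternary carbon should be too hindered and electron-poor to take part.

Step 11
Reactants: 17 benzyl (2E)-3-{(6S,7R)-7-TBSO-6-{(1S)-1-[(2S)-4-methyl-5-oxo-2,5-dihydrofuran-2-yl]propyl}-1,4-dioxaspiro[4.5]decan-6-yl}prop-2-enoate
Product: 18 benzyl [(3S,3aR,4S,5S,6S,6aS)-6-ethyl-3-methyl-2-oxohexahydrocyclopenta[b]furan-4-yl]acetate with C5 spiro to C6 of (7R)-7-TBSO-1,4-dioxaspiro[4.5]decane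
Conditions: SmI2 (3 equiv), THF/HMPA, t-BuOH (3 equiv), −78 → −20 °C
Reagents that add atoms: none
Why: Divalent samarium transfers one electron to the enoate (or to the butenolide, an acceptor of similar potential), and the β-carbon of the radical anion adds to the β-carbon of the other acceptor; a second electron turns the α-lactone radical into a samarium enolate, and t-BuOH protonates both enolates, so the net change is one C–C bond and two hydrogens. The closest known chemistry is the cathodic or SmI2-promoted hydrocyclisation of tethered bis-enoates and the SmI2 cyclisation of unsaturated esters and lactones. The cyclopentane closes 5-exo-trig onto the butenolide. The lactone β-carbon must bond on the face that carries the tether, so the ring fusion is cis. At the carbon bearing the ester arm, the chair-like transition state with the enolate arm turned away from the lactone should place CH2CO2Bn trans to the lactone α-carbon. The methyl-bearing carbon is set by protonation of the lactone enolate from the convex face by the bulky alcohol, which puts methyl on the concave face under kinetic control. The step needs coupling to outrun simple saturation; the quaternary carbon holds the two β-carbons within bonding distance and the proton donor is kept to a few equivalents. Benzyl ester, dioxolane and silyl ether are inert to SmI2 under these conditions.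

Step 12
Reactants: 18 benzyl [(3S,3aR,4S,5S,6S,6aS)-6-ethyl-3-methyl-2-oxohexahydrocyclopenta[b]furan-4-yl]acetate with C5 spiro to C6 of (7R)-7-TBSO-1,4-dioxaspiro[4.5]decane
Product: 19 [(3S,3aR,4S,5S,6S,6aS)-6-ethyl-3-methyl-2-oxohexahydrocyclopenta[b]furan-4-yl]acetic acid with C5 spiro to C6 of (7R)-7-TBSO-1,4-dioxaspiro[4.5]decane
Conditions: H2 (1 atm), 10% Pd/C, EtOAc, rt
Reagents that add atoms: none
Why: Hydrogenolysis of the benzyl ester; no alkene is left, and lactone, ketal and silyl ether are inert.

Step 13
Reactants: 19 [(3S,3aR,4S,5S,6S,6aS)-6-ethyl-3-methyl-2-oxohexahydrocyclopenta[b]furan-4-yl]acetic acid with C5 spiro to C6 of (7R)-7-TBSO-1,4-dioxaspiro[4.5]decane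
Product: 20 (3S,3aR,4S,5S,6S,6aS)-6-ethyl-4-(2-hydroxyethyl)-3-methylhexahydrocyclopenta[b]furan-2-one with C5 spiro to C6 of (7R)-7-TBSO-1,4-dioxaspiro[4.5]decane
Conditions: BH3·THF (1.5 equiv), THF, 0 °C
Reagents that add atoms: none
Why: Borane reduces the carboxylic acid through its acyloxyborane much faster than it reduces a γ-lactone.

Step 14
Reactants: 20 (3S,3aR,4S,5S,6S,6aS)-6-ethyl-4-(2-hydroxyethyl)-3-methylhexahydrocyclopenta[b]furan-2-one with C5 spiro to C6 of (7R)-7-TBSO-1,4-dioxaspiro[4.5]decane
Product: 21 [(3S,3aR,4S,5S,6S,6aS)-6-ethyl-3-methyl-2-oxohexahydrocyclopenta[b]furan-4-yl]acetaldehyde with C5 spiro to C6 of (7R)-7-TBSO-1,4-dioxaspiro[4.5]decane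
Conditions: Dess–Martin periodinane, NaHCO3, CH2Cl2, rt
Reagents that add atoms: none
Why: Buffered Dess–Martin oxidation of the primary alcohol; the aldehyde has no stereocentre at its α-carbon.

Step 15
Reactants: 21 [(3S,3aR,4S,5S,6S,6aS)-6-ethyl-3-methyl-2-oxohexahydrocyclopenta[b]furan-4-yl]acetaldehyde with C5 spiro to C6 of (7R)-7-TBSO-1,4-dioxaspiro[4.5]decane; 22 (S)-tert-butanesulfinamide
Product: 23 (S)-N-{(E)-2-[(3S,3aR,4S,5S,6S,6aS)-6-ethyl-3-methyl-2-oxohexahydrocyclopenta[b]furan-4-yl]ethylidene}-2-methylpropane-2-sulfinamide with C5 spiro to C6 of (7R)-7-TBSO-1,4-dioxaspiro[4.5]decane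
Conditions: CuSO4 (anhydrous), CH2Cl2, rt
Reagents that add atoms: none
Why: Condensation to the N-sulfinyl aldimine with CuSO4 as water scavenger; the sulfur stereocentre is not touched.

Step 16
Reactants: 24 3-methylfuran-2(5H)-one
Product: 25 3-methyl-2-(triisopropylsilyloxy)furan
Conditions: TIPSOTf, Et3N, CH2Cl2, 0 °C
Reagents that add atoms: triisopropylsilyl trifluoromethanesulfonate, CC(C)[Si](OS(=O)(=O)C(F)(F)F)(C(C)C)C(C)C
Why: O-Silylation of the butenolide dienolate gives the isolable 2-silyloxyfuran.

Step 17
Reactants: 23 (S)-N-{(E)-2-[(3S,3aR,4S,5S,6S,6aS)-6-ethyl-3-methyl-2-oxohexahydrocyclopenta[b]furan-4-yl]ethylidene}-2-methylpropane-2-sulfinamide with C5 spiro to C6 of (7R)-7-TBSO-1,4-dioxaspiro[4.5]decane; 25 3-methyl-2-(triisopropylsilyloxy)furan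
Product: 26 (S)-N-{(1R)-2-[(3S,3aR,4S,5S,6S,6aS)-6-ethyl-3-methyl-2-oxohexahydrocyclopenta[b]furan-4-yl]-1-[(2R)-4-methyl-5-oxo-2,5-dihydrofuran-2-yl]ethyl}-2-methylpropane-2-sulfinamide with C5 spiro to C6 of (7R)-7-TBSO-1,4-dioxaspiro[4.5]decane
Conditions: TMSOTf (0.2 equiv), CH2Cl2, −78 °C
Reagents that add atoms: none
Why: Vinylogous Mukaiyama–Mannich reaction: the silyloxyfuran attacks through its γ-carbon on the silyl-activated imine in an open transition state. The tert-butylsulfinyl group shields one face, which with the (S)-auxiliary should give the (R)-configured N–CH carbon, and the threo N/O relation follows the usual preference of 2-silyloxyfurans under Lewis acid. Catalytic TMSOTf at −78 °C is meant to leave the dioxolane alone.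

Step 18
Reactants: 26 (S)-N-{(1R)-2-[(3S,3aR,4S,5S,6S,6aS)-6-ethyl-3-methyl-2-oxohexahydrocyclopenta[b]furan-4-yl]-1-[(2R)-4-methyl-5-oxo-2,5-dihydrofuran-2-yl]ethyl}-2-methylpropane-2-sulfinamide with C5 spiro to C6 of (7R)-7-TBSO-1,4-dioxaspiro[4.5]decane
Product: 27 (S)-N-{(1R)-2-[(3S,3aR,4S,5S,6S,6aS)-6-ethyl-3-methyl-2-oxohexahydrocyclopenta[b]furan-4-yl]-1-[(2R,4R)-4-methyl-5-oxooxolan-2-yl]ethyl}-2-methylpropane-2-sulfinamide with C5 spiro to C6 of (7R)-7-TBSO-1,4-dioxaspiro[4.5]decane
Conditions: H2 (3 atm), 5% Rh/Al2O3, EtOAc, rt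
Reagents that add atoms: none
Why: Heterogeneous hydrogenation of the butenolide from the face opposite its bulky γ-substituent should place the methyl group cis to that substituent (cis-2,4-disubstituted lactone).

Step 19
Reactants: 27 (S)-N-{(1R)-2-[(3S,3aR,4S,5S,6S,6aS)-6-ethyl-3-methyl-2-oxohexahydrocyclopenta[b]furan-4-yl]-1-[(2R,4R)-4-methyl-5-oxooxolan-2-yl]ethyl}-2-methylpropane-2-sulfinamide with C5 spiro to C6 of (7R)-7-TBSO-1,4-dioxaspiro[4.5]decane
Product: 29 (3S,3aR,4S,5S,6S,6aS)-4-{(2R)-2-azido-2-[(2R,4R)-4-methyl-5-oxooxolan-2-yl]ethyl}-6-ethyl-3-methylhexahydrocyclopenta[b]furan-2-one with C5 spiro to C6 of (7R)-7-TBSO-1,4-dioxaspiro[4.5]decane, via amine hydrochloride 28 (not isolated)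
Conditions: HCl (4 M in dioxane, 2 equiv), MeOH, 0 °C; then imidazole-1-sulfonyl azide hydrogen sulfate, NaHCO3, CuSO4·5H2O (2 mol %), MeOH/H2O, 0 °C → rt
Reagents that add atoms: imidazole-1-sulfonyl azide hydrogen sulfate, [N-]=[N+]=NS(=O)(=O)n1ccnc1.OS(=O)(=O)O
Why: Acid cleaves the N–S bond, and Cu-catalysed diazo transfer converts the amine into the azide with retention at carbon. The ammonium salt is neutralised only in the presence of the transfer reagent, so that azide formation should outrun O→N acyl shift from the neighbouring lactone; the ketal prevents imine formation.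

Step 20
Reactants: 29 (3S,3aR,4S,5S,6S,6aS)-4-{(2R)-2-azido-2-[(2R,4R)-4-methyl-5-oxooxolan-2-yl]ethyl}-6-ethyl-3-methylhexahydrocyclopenta[b]furan-2-one with C5 spiro to C6 of (7R)-7-TBSO-1,4-dioxaspiro[4.5]decane
Product: 30 (3S,3aR,4S,5S,6S,6aS)-4-{(2R)-2-azido-2-[(2R,4R)-4-methyl-5-oxooxolan-2-yl]ethyl}-6-ethyl-3-methylhexahydrocyclopenta[b]furan-2-one with C5 spiro to C2 of (3R)-3-TBSO-cyclohexan-1-one
Conditions: PPTS, acetone/H2O (10:1), 55 °C
Reagents that add atoms: water, O
Why: Mild acid-catalysed ketal hydrolysis frees the ketone; the secondary silyl ether, the azide and both lactones tolerate pyridinium tosylate.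

Step 21
Reactants: 30 (3S,3aR,4S,5S,6S,6aS)-4-{(2R)-2-azido-2-[(2R,4R)-4-methyl-5-oxooxolan-2-yl]ethyl}-6-ethyl-3-methylhexahydrocyclopenta[b]furan-2-one with C5 spiro to C2 of (3R)-3-TBSO-cyclohexan-1-one
Product: 31 TBS ether of 32 at the carbinol oxygen
Conditions: CF3CO2H, CH2Cl2, 0 °C → rt
Reagents that add atoms: none
Why: Intramolecular Schmidt reaction: the azide adds to the protonated ketone to give a six-membered azidohydrin, and N2 leaves with a 1,2-shift of the bond antiperiplanar to the diazonium group. With the silyloxy group equatorial the azide tether is axial on the cyclohexane, which lets the ring CH2–C bond lie anti to an axial N2+ and migrate to nitrogen, giving the bridged lactam. No stereocentre is involved.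

Step 22
Reactants: 31 TBS ether of 32 at the carbinol oxygen
Product: 32 target CNP0120800.1
Conditions: HF·pyridine, pyridine, THF, 0 °C → rt
Reagents that add atoms: none
Why: Pyridine-buffered fluoride desilylation, mild enough for the twisted amide and both lactones.

## Compound list

1 | cyclohexane-1,3-dione | O=C1CCCC(=O)C1 | starting material
2 | benzyl acrylate | C=CC(=O)OCc1ccccc1 | starting material
3 | benzyl 3-(2,6-dioxocyclohexyl)propanoate | O=C(CCC1C(=O)CCCC1=O)OCc1ccccc1 | intermediate
4 | (Z)-pent-2-en-1-ol | CC/C=C\CO | starting material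
5 | benzyl 3-{6-oxo-2-[(2Z)-pent-2-en-1-yloxy]cyclohex-1-en-1-yl}propanoate | CC/C=C\COC1=C(CCC(=O)OCc2ccccc2)C(=O)CCC1 | intermediate
6 | benzyl 3-{(6R)-6-hydroxy-2-[(2Z)-pent-2-en-1-yloxy]cyclohex-1-en-1-yl}propanoate (allylic alcohol) | CC/C=C\COC1=C(CCC(=O)OCc2ccccc2)[C@H](O)CCC1 | intermediate
7 | benzyl 3-{(6R)-6-TBSO-2-[(2Z)-pent-2-en-1-yloxy]cyclohex-1-en-1-yl}propanoate | CC/C=C\COC1=C(CCC(=O)OCc2ccccc2)[C@H](O[Si](C)(C)C(C)(C)C)CCC1 | intermediate
8 | benzyl 3-{(1S,2R)-2-TBSO-6-oxo-1-[(3R)-pent-1-en-3-yl]cyclohexyl}propanoate | CC[C@H](C=C)[C@]1(CCC(=O)OCc2ccccc2)C(=O)CCC[C@H]1O[Si](C)(C)C(C)(C)C | intermediate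
9 | benzyl 3-{(6S,7R)-7-TBSO-6-[(3R)-pent-1-en-3-yl]-1,4-dioxaspiro[4.5]decan-6-yl}propanoate | CC[C@H](C=C)[C@]1(CCC(=O)OCc2ccccc2)C3(OCCO3)CCC[C@H]1O[Si](C)(C)C(C)(C)C | intermediate
10 | α-selanyl ester: 9 with a phenylselanyl group at the ester α-carbon (both epimers) | CC[C@H](C=C)[C@]1(CC([Se]c2ccccc2)C(=O)OCc2ccccc2)C3(OCCO3)CCC[C@H]1O[Si](C)(C)C(C)(C)C | intermediate
11 | benzyl (2E)-3-{(6S,7R)-7-TBSO-6-[(3R)-pent-1-en-3-yl]-1,4-dioxaspiro[4.5]decan-6-yl}prop-2-enoate | CC[C@H](C=C)[C@]1(/C=C/C(=O)OCc2ccccc2)C3(OCCO3)CCC[C@H]1O[Si](C)(C)C(C)(C)C | intermediate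
12 | benzyl (2E)-3-{(6S,7R)-7-TBSO-6-[(2S)-1-oxobutan-2-yl]-1,4-dioxaspiro[4.5]decan-6-yl}prop-2-enoate | CC[C@H](C=O)[C@]1(/C=C/C(=O)OCc2ccccc2)C3(OCCO3)CCC[C@H]1O[Si](C)(C)C(C)(C)C | intermediate
13 | vinylmagnesium bromide | C=C[Mg]Br | starting material
14 | benzyl (2E)-3-{(6S,7R)-7-TBSO-6-[(3S,4S)-4-hydroxyhex-5-en-3-yl]-1,4-dioxaspiro[4.5]decan-6-yl}prop-2-enoate | CC[C@H]([C@@H](O)C=C)[C@]1(/C=C/C(=O)OCc2ccccc2)C3(OCCO3)CCC[C@H]1O[Si](C)(C)C(C)(C)C | intermediate
15 | methacryloyl chloride | CC(=C)C(=O)Cl | starting material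
16 | benzyl (2E)-3-{(6S,7R)-7-TBSO-6-[(3S,4S)-4-(2-methylprop-2-enoyloxy)hex-5-en-3-yl]-1,4-dioxaspiro[4.5]decan-6-yl}prop-2-enoate | CC[C@H]([C@@H](OC(=O)C(C)=C)C=C)[C@]1(/C=C/C(=O)OCc2ccccc2)C3(OCCO3)CCC[C@H]1O[Si](C)(C)C(C)(C)C | intermediate
17 | benzyl (2E)-3-{(6S,7R)-7-TBSO-6-{(1S)-1-[(2S)-4-methyl-5-oxo-2,5-dihydrofuran-2-yl]propyl}-1,4-dioxaspiro[4.5]decan-6-yl}prop-2-enoate | CC[C@H]([C@H]1OC(=O)C(C)=C1)[C@]2(/C=C/C(=O)OCc4ccccc4)C3(OCCO3)CCC[C@H]2O[Si](C)(C)C(C)(C)C | intermediate
18 | benzyl [(3S,3aR,4S,5S,6S,6aS)-6-ethyl-3-methyl-2-oxohexahydrocyclopenta[b]furan-4-yl]acetate with C5 spiro to C6 of (7R)-7-TBSO-1,4-dioxaspiro[4.5]decane | CC[C@@H]1[C@H]2OC(=O)[C@@H](C)[C@H]2[C@H](CC(=O)OCc5ccccc5)[C@]13C4(OCCO4)CCC[C@H]3O[Si](C)(C)C(C)(C)C | intermediate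
19 | [(3S,3aR,4S,5S,6S,6aS)-6-ethyl-3-methyl-2-oxohexahydrocyclopenta[b]furan-4-yl]acetic acid with C5 spiro to C6 of (7R)-7-TBSO-1,4-dioxaspiro[4.5]decane | CC[C@@H]1[C@H]2OC(=O)[C@@H](C)[C@H]2[C@H](CC(=O)O)[C@]13C4(OCCO4)CCC[C@H]3O[Si](C)(C)C(C)(C)C | intermediate
20 | (3S,3aR,4S,5S,6S,6aS)-6-ethyl-4-(2-hydroxyethyl)-3-methylhexahydrocyclopenta[b]furan-2-one with C5 spiro to C6 of (7R)-7-TBSO-1,4-dioxaspiro[4.5]decane | CC[C@@H]1[C@H]2OC(=O)[C@@H](C)[C@H]2[C@H](CCO)[C@]13C4(OCCO4)CCC[C@H]3O[Si](C)(C)C(C)(C)C | intermediate
21 | [(3S,3aR,4S,5S,6S,6aS)-6-ethyl-3-methyl-2-oxohexahydrocyclopenta[b]furan-4-yl]acetaldehyde with C5 spiro to C6 of (7R)-7-TBSO-1,4-dioxaspiro[4.5]decane | CC[C@@H]1[C@H]2OC(=O)[C@@H](C)[C@H]2[C@H](CC=O)[C@]13C4(OCCO4)CCC[C@H]3O[Si](C)(C)C(C)(C)C | intermediate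
22 | (S)-tert-butanesulfinamide | CC(C)(C)[S@](=O)N | starting material
23 | (S)-N-{(E)-2-[(3S,3aR,4S,5S,6S,6aS)-6-ethyl-3-methyl-2-oxohexahydrocyclopenta[b]furan-4-yl]ethylidene}-2-methylpropane-2-sulfinamide with C5 spiro to C6 of (7R)-7-TBSO-1,4-dioxaspiro[4.5]decane | CC[C@@H]1[C@H]2OC(=O)[C@@H](C)[C@H]2[C@H](C/C=N/[S@@](=O)C(C)(C)C)[C@]13C4(OCCO4)CCC[C@H]3O[Si](C)(C)C(C)(C)C | intermediate
24 | 3-methylfuran-2(5H)-one | CC1=CCOC1=O | starting material
25 | 3-methyl-2-(triisopropylsilyloxy)furan | Cc1ccoc1O[Si](C(C)C)(C(C)C)C(C)C | intermediate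
26 | (S)-N-{(1R)-2-[(3S,3aR,4S,5S,6S,6aS)-6-ethyl-3-methyl-2-oxohexahydrocyclopenta[b]furan-4-yl]-1-[(2R)-4-methyl-5-oxo-2,5-dihydrofuran-2-yl]ethyl}-2-methylpropane-2-sulfinamide with C5 spiro to C6 of (7R)-7-TBSO-1,4-dioxaspiro[4.5]decane | CC[C@@H]1[C@H]2OC(=O)[C@@H](C)[C@H]2[C@H](C[C@@H](N[S@@](=O)C(C)(C)C)[C@@H]6OC(=O)C(C)=C6)[C@]13C4(OCCO4)CCC[C@H]3O[Si](C)(C)C(C)(C)C | intermediate
27 | (S)-N-{(1R)-2-[(3S,3aR,4S,5S,6S,6aS)-6-ethyl-3-methyl-2-oxohexahydrocyclopenta[b]furan-4-yl]-1-[(2R,4R)-4-methyl-5-oxooxolan-2-yl]ethyl}-2-methylpropane-2-sulfinamide with C5 spiro to C6 of (7R)-7-TBSO-1,4-dioxaspiro[4.5]decane | CC[C@@H]1[C@H]2OC(=O)[C@@H](C)[C@H]2[C@H](C[C@@H](N[S@@](=O)C(C)(C)C)[C@H]6C[C@@H](C)C(=O)O6)[C@]13C4(OCCO4)CCC[C@H]3O[Si](C)(C)C(C)(C)C | intermediate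
28 | amine hydrochloride: 27 with NH2·HCl in place of the sulfinylamino group | CC[C@@H]1[C@H]2OC(=O)[C@@H](C)[C@H]2[C@H](C[C@@H](N)[C@H]6C[C@@H](C)C(=O)O6)[C@]13C4(OCCO4)CCC[C@H]3O[Si](C)(C)C(C)(C)C.Cl | intermediate
29 | (3S,3aR,4S,5S,6S,6aS)-4-{(2R)-2-azido-2-[(2R,4R)-4-methyl-5-oxooxolan-2-yl]ethyl}-6-ethyl-3-methylhexahydrocyclopenta[b]furan-2-one with C5 spiro to C6 of (7R)-7-TBSO-1,4-dioxaspiro[4.5]decane | CC[C@@H]1[C@H]2OC(=O)[C@@H](C)[C@H]2[C@H](C[C@@H](N=[N+]=[N-])[C@H]6C[C@@H](C)C(=O)O6)[C@]13C4(OCCO4)CCC[C@H]3O[Si](C)(C)C(C)(C)C | intermediate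
30 | (3S,3aR,4S,5S,6S,6aS)-4-{(2R)-2-azido-2-[(2R,4R)-4-methyl-5-oxooxolan-2-yl]ethyl}-6-ethyl-3-methylhexahydrocyclopenta[b]furan-2-one with C5 spiro to C2 of (3R)-3-TBSO-cyclohexan-1-one | CC[C@@H]1[C@H]2OC(=O)[C@@H](C)[C@H]2[C@H](C[C@@H](N=[N+]=[N-])[C@H]6C[C@@H](C)C(=O)O6)[C@]13C(=O)CCC[C@H]3O[Si](C)(C)C(C)(C)C | intermediate
31 | TBS ether of 32 at the carbinol oxygen | CC[C@@H]1[C@H]2OC(=O)[C@@H](C)[C@H]2[C@@H]2C[C@H]([C@H]3C[C@@H](C)C(=O)O3)N3CCC[C@@H](O[Si](C)(C)C(C)(C)C)[C@@]12C3=O | intermediate
32 | target CNP0120800.1 (bridged lactam with fused and pendant α-methyl-γ-butyrolactones; configuration as in the SMILES) | CC[C@@H]1[C@H]2OC(=O)[C@@H](C)[C@H]2[C@@H]2C[C@H]([C@H]3C[C@@H](C)C(=O)O3)N3CCC[C@@H](O)[C@@]12C3=O | target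

## Step count and least certain steps

Total step count: 22. Longest linear sequence: 21 steps (steps 1–15 and 17–22, from cyclohexane-1,3-dione); step 16 is a one-step side branch.

**Step 11 (key step).** What may go wrong: plain saturation of one or both alkenes without C–C bond formation, closure with the ester arm cis to the lactone, or protonation of the lactone enolate from the concave face. Electron transfer and protonation compete with a cyclisation that has to form a bond to a carbon next to a quaternary centre. Fallback: from 17, conjugate addition of PhSeNa (from PhSeSePh and NaBH4) to the unhindered butenolide β-carbon gives β-phenylselanyl lactone F1. Treatment with Bu3SnH and AIBN in benzene at 80 °C generates the lactone β-radical, which adds 5-exo to the enoate β-carbon and returns to 18. In either route a wrong methyl configuration can be reset by enolate formation with LiN(iPr)2 and kinetic protonation with a hindered phenol.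

**Step 21.** What may go wrong: migration of the quaternary carbon instead of the ring CH2, giving the fused lactam, because an equatorial diazonium group places the quaternary C–C bond antiperiplanar. Loss of the silyl group in acid would also change the conformational bias. Fallback: from 30, TMSOTf and Et3N give trimethylsilyl enol ether F2 (the ketone can enolise only towards the CH2). Ozonolysis cleaves the C=C bond to seco acid–aldehyde F3. Staudinger reduction (PMe3, H2O) followed by carbodiimide coupling closes the unstrained six-membered lactam F4. CF3CO2H and Et3SiH then join the lactam nitrogen to the aldehyde carbon by N-acyliminium reduction, coming back at 31. This route is longer, and its last ring closure has to twist a planar amide.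

**Step 17.** What may go wrong: attack on the other imine face, erosion of the threo preference, or ionisation of the dioxolane by the silyl triflate. Both stereocentres depend on open transition-state preferences. Fallback: from 23, addition of 4-methyl-2-furyllithium (from 3-methylfuran and BuLi) sets only the N–CH carbon and gives furyl sulfinamide F5. Singlet oxygen with iPr2NEt converts the furan into 5-hydroxybutenolide F6. Reduction of its keto-acid form with NaBH4 and CeCl3·7H2O (or a chelating hydride, whichever gives the threo alcohol) and lactonisation come back at 26.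

**Step 4.** What may go wrong: leakage through a boat transition state, since the chair carries a pseudo-axial ethyl group, which would give the epimer at the ethyl-bearing carbon; thermal loss of silanol is a second possibility. Fallback: from 8 the mixture is carried through steps 5 to 7. The stereocentre is then α to the aldehyde, so the separated epimeric aldehyde F7 is equilibrated through its enol (DBU, CH2Cl2) and fed back into 12, replacing kinetic control by a thermodynamic correction with recycling.

**Step 3.** What may go wrong: slow reduction of the electron-rich vinylogous ester carbonyl, which lets uncatalysed borane reduction or hydroboration of the Z-alkene compete; hydrolysis of the alkoxy allylic alcohol to an enone on work-up. Fallback: from 3, PPh3, I2 and Et3N give β-iodoenone F8, an ordinary enone for the oxazaborolidine reduction. Reduction and silylation give iodide F9. Coupling with 4 using CuI, a phenanthroline ligand and Cs2CO3 in hot toluene forms the allyl vinyl ether, coming back at 7, which rearranges to 8 under the same conditions.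

**Step 10.** What may go wrong: engagement of the enoate alkene by the ruthenium alkylidene (cyclopentene formation with loss of the acrylate unit), or stalling at the hindered 1,1-disubstituted alkene. Fallback: from 12, Barbier addition of the allylzinc reagent from ethyl 2-(bromomethyl)acrylate gives α-methylene lactone F10 in the Felkin–Anh sense. RhCl3·3H2O-catalysed migration of the exocyclic alkene into the ring comes back at 17; steps 8 and 9 are then not needed.

## Further compounds

F1 | step 11 | benzyl (2E)-3-{(6S,7R)-7-TBSO-6-{(1S)-1-[(2R)-4-methyl-5-oxo-3-(phenylselanyl)oxolan-2-yl]propyl}-1,4-dioxaspiro[4.5]decan-6-yl}prop-2-enoate | CC[C@H]([C@H]1OC(=O)C(C)C1[Se]c5ccccc5)[C@]2(/C=C/C(=O)OCc4ccccc4)C3(OCCO3)CCC[C@H]2O[Si](C)(C)C(C)(C)C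
F2 | step 21 | trimethylsilyl enol ether of 30 (C=C towards the ring CH2) | CC[C@@H]1[C@H]2OC(=O)[C@@H](C)[C@H]2[C@H](C[C@@H](N=[N+]=[N-])[C@H]6C[C@@H](C)C(=O)O6)[C@]13C(O[Si](C)(C)C)=CCC[C@H]3O[Si](C)(C)C(C)(C)C
F3 | step 21 | seco acid–aldehyde: carboxylic acid on the quaternary carbon and (1R)-1-TBSO-4-oxobutyl chain | CC[C@@H]1[C@H]2OC(=O)[C@@H](C)[C@H]2[C@H](C[C@@H](N=[N+]=[N-])[C@H]6C[C@@H](C)C(=O)O6)[C@@]1(C(=O)O)[C@@H](CCC=O)O[Si](C)(C)C(C)(C)C
F4 | step 21 | six-membered N–H lactam bearing the (1R)-1-TBSO-4-oxobutyl chain on the quaternary carbon | CC[C@@H]1[C@H]2OC(=O)[C@@H](C)[C@H]2[C@@H]2C[C@H]([C@H]3C[C@@H](C)C(=O)O3)NC(=O)[C@]12[C@@H](CCC=O)O[Si](C)(C)C(C)(C)C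
F5 | step 17 | (S)-N-[(1R)-1-(4-methylfuran-2-yl)ethyl]sulfinamide analogue of 26 | CC[C@@H]1[C@H]2OC(=O)[C@@H](C)[C@H]2[C@H](C[C@@H](N[S@@](=O)C(C)(C)C)c6cc(C)co6)[C@]13C4(OCCO4)CCC[C@H]3O[Si](C)(C)C(C)(C)C
F6 | step 17 | 5-hydroxy-3-methyl-5-substituted furan-2(5H)-one analogue of 26 (hemiketal epimers) | CC[C@@H]1[C@H]2OC(=O)[C@@H](C)[C@H]2[C@H](C[C@@H](N[S@@](=O)C(C)(C)C)C6(O)OC(=O)C(C)=C6)[C@]13C4(OCCO4)CCC[C@H]3O[Si](C)(C)C(C)(C)C
F7 | step 4 | benzyl (2E)-3-{(6S,7R)-7-TBSO-6-[(2R)-1-oxobutan-2-yl]-1,4-dioxaspiro[4.5]decan-6-yl}prop-2-enoate (epimer of 12) | CC[C@@H](C=O)[C@]1(/C=C/C(=O)OCc2ccccc2)C3(OCCO3)CCC[C@H]1O[Si](C)(C)C(C)(C)C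
F8 | step 3 | benzyl 3-(2-iodo-6-oxocyclohex-1-en-1-yl)propanoate | O=C1CCCC(I)=C1CCC(=O)OCc1ccccc1
F9 | step 3 | benzyl 3-[(6R)-6-TBSO-2-iodocyclohex-1-en-1-yl]propanoate | IC1=C(CCC(=O)OCc2ccccc2)[C@H](O[Si](C)(C)C(C)(C)C)CCC1
F10 | step 10 | benzyl (2E)-3-{(6S,7R)-7-TBSO-6-{(1S)-1-[(2S)-4-methylidene-5-oxooxolan-2-yl]propyl}-1,4-dioxaspiro[4.5]decan-6-yl}prop-2-enoate | CC[C@H]([C@H]1OC(=O)C(=C)C1)[C@]2(/C=C/C(=O)OCc4ccccc4)C3(OCCO3)CCC[C@H]2O[Si](C)(C)C(C)(C)C
A1 | alternative 1 | N-(4-methoxybenzyl)-N-[(2R)-1-TBSO-pent-4-en-2-yl]pent-2-ynamide (amide-tethered enyne) | CCC#CC(=O)N(Cc1ccc(OC)cc1)[C@@H](CO[Si](C)(C)C(C)(C)C)CC=C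
A2 | alternative 1 | bicyclic lactam enone | CCC1=C2C(=O)N(Cc3ccc(OC)cc3)[C@@H](CO[Si](C)(C)C(C)(C)C)C[C@H]2CC1=O
A3 | alternative 2 | α-bromo N–H six-membered lactam fused to the lactone-bearing cyclopentane | CC[C@@H]1[C@H]2OC(=O)[C@@H](C)[C@H]2[C@@H]2C[C@H]([C@H]3C[C@@H](C)C(=O)O3)NC(=O)C12Br
A4 | alternative 2 | furan | c1ccoc1
A5 | alternative 2 | oxygen-bridged cycloadduct | CC[C@@H]1[C@H]2OC(=O)[C@@H](C)[C@H]2[C@@H]2C[C@H]([C@H]3C[C@@H](C)C(=O)O3)N3[C@@H]4C=C[C@@H](O4)[C@@]12C3=O
A6 | alternative 3 | methylketene | CC=C=O
A7 | alternative 3 | cyclopenta-1,3-diene | C1=CC=CC1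
A8 | alternative 3 | endo-7-methylbicyclo[3.2.0]hept-2-en-6-one (racemic; reacting enantiomer drawn) | C1[C@H]2C(=O)[C@@H](C)[C@H]2C=C1
A9 | alternative 3 | cyclopentene-fused α-methyl-γ-butyrolactone | C1[C@H]2OC(=O)[C@@H](C)[C@H]2C=C1
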